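The numbers were chosen freely; the rest is arithmetic.

The mono adduct is the wanted species, and the question is how much of it stands at the end as the partner charge grows while the starting material, fed in portions, stays the same.

    starting material + partner → mono adduct (k1 = 34 M⁻¹ s⁻¹)
    partner + mono adduct → double product (k2 = 6.5 M⁻¹ s⁻¹)
    partner + double product → triple product (k3 = 72 M⁻¹ s⁻¹)
    partner + triple product → tetra adduct (k4 = 190 M⁻¹ s⁻¹)
    partner → decomposed reagent (k5 = 0.054 s⁻¹)

common to all: starting material 5.0 mM (in portions, 4); time 20 s
- amber: partner 5.00 mM; the portions of starting material follow each other after 0.50 s, the first at the start
- red: partner 8.00 mM; the portions of starting material follow each other after 0.50 s, the first at the start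
- ochre: partner 12.0 mM; the portions of starting material follow each other after 0.50 s, the first at the start
- violet: partner 15.0 mM; the portions of starting material follow each other after 0.50 s, the first at the start
- green: partner 25.0 mM; the portions of starting material follow each other after 0.50 s, the first at the start

- "hardly changes" means that all values lie within two and a half points (for a concentration: within two and a half percent of the largest)
- run time (amber): 20 s

* amount of mono adduct at the end, in percent of the starting material charged for amber, red, ochre, violet, green, in this order
* the course of these numbers from the first flask to the last (falls all the way / falls, then rises / rises, then falls / rises all the way / hardly changes)

With the first step by itself, starting material and partner combine one to one, and the half-life of starting material by this step alone, with partner as charged, is 4.1 s in amber, shorter than the run of 20 s. Each flask holds at least as much partner as the charge of 5.0 mM, so the number heads for 100 percent.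

Adding the second step changes the picture. Mono adduct now gains by the first step and loses by the second, and both rates carry the partner as a factor, so dividing one by the other removes both partner and clock. Mono adduct then follows one curve against the starting material left, and growth stops where mono adduct over starting material equals 34 M⁻¹ s⁻¹ over 6.5 M⁻¹ s⁻¹, which is 5.23. This is the crossing ratio, the usual selectivity factor. Integrating the curve for a single charge places the crossing at 12.9% of the starting material left, where the curve tops out at 67.6% mono adduct. The portions arrive within 1.50 s, shorter than that half-life in amber, so the curve for a single charge serves as an approximation. More partner moves a flask further along this curve, so the row should rise while flasks end short of the crossing and fall once they end beyond it.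

The remaining steps touch neither starting material nor mono adduct, so they leave the curve in place and set the price of reaching the crossing in partner. Conversion of starting material costs 4.35 mM. Mono adduct lost beyond that is reckoned at the full 3 partners each, as an estimate, since in amber, with partner as charged, double product has a half-life of 1.9 s, shorter than the 21 s of mono adduct, and this adds 2.92 mM. Decomposition runs on the same time integral of partner as the first step, so it takes 3.25 mM. The crossing therefore needs about 10.5 mM of partner, counting the whole charge as consumed by the end, a rough step, since 20 s is 1.56 half-lives of decomposition. Red, with 8.00 mM, lies below this and ochre, with 12.0 mM, above it.

The forecast gives 51%, 64%, 67%, 64% and 46%, a course that rises, then falls, holding that “the yield peaks near 12 mM and drops again”.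

The flasks give 52.1%, 64.4%, 67.0%, 63.5% and 42.9%, a course that rises, then falls. The row turns at 11 mM of partner, where it reads 67.4%, beside the reckoned 10.5 mM and 67.6%. Ochre ends with mono adduct over starting material at 6.57, above the crossing ratio of 5.23, and after 200 s it holds 66.5%, less than its 67.0%. Red ends at 2.72, below that ratio, and after 200 s it holds 65.3%, more than its 64.4%.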